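**Plan**

- Numbering: ring carbon C1' carries the chain, C3' and C4' carry the hydroxyls, and chain carbon C5 is the ketone.
- The enabling feature is the benzene ring itself: the adjacent oxygenated carbons C3'–C4' are the two carbons of symmetric vinylene carbonate, and C2'–C1'–C6'–C5' is a buta-1,3-diene substituted at its 2-position by the keto chain.
- Retrosynthesis: the catechol is taken back through its diketo tautomer to a cis-diol carbonate, and ring bonds C2'–C3' and C4'–C5' are cut ([4+2]). The diene's C1'=C2' and C5'=C6' bonds are cut to a terminal alkyne plus ethylene, and chain bond C5–C6 to a Weinreb amide plus a C15 Grignard reagent.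
- Forward: Weinreb amide, then enyne metathesis to the diene, then the C15 chain by Grignard addition, then the only ring by Diels–Alder reaction, then carbonate removal and double oxidation with aromatisation.
- Stereochemistry: the target has none. The two cis centres made in the cycloaddition (suprafacial addition to a ring-locked Z-alkene, racemic) are erased on aromatisation.

Key step: step 4

Remark: because the target is achiral, cycloadduct 11 and diol 12 are carried as racemates; their SMILES show one enantiomer of the cis pair.

**Route**

Step 1
Reactants: 1 hept-6-ynoic acid
Product: 3 N-methoxy-N-methylhept-6-ynamide, via acyl imidazole 2 (not isolated)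
Conditions: CDI (1.1 equiv), CH2Cl2, rt, 1 h; then MeNHOMe·HCl (1.2 equiv), rt, 12 h
Reagents that add atoms: N,O-dimethylhydroxylamine hydrochloride, CNOC.Cl
Why: Weinreb amide formation by carbonyldiimidazole activation, in which the acid is converted into acyl imidazole 2 with loss of CO2 and the hydroxylamine, freed from its salt by the released imidazole, displaces imidazole while the terminal alkyne stays untouched.

Step 2
Reactants: 3 N-methoxy-N-methylhept-6-ynamide; 4 ethylene
Product: 5 N-methoxy-N-methyl-6-methylideneoct-7-enamide
Conditions: ethylene (1 atm), second-generation Grubbs catalyst RuCl2(=CHPh)(PCy3)(H2IMes) (5 mol%), toluene, 80 °C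
Reagents that add atoms: none
Why: Enyne cross-metathesis with ethylene, in which the ruthenium methylidene adds to the terminal alkyne, the resulting vinylcarbene is intercepted by ethylene and the 2-substituted buta-1,3-diene is released, the remote Weinreb amide being a tolerated spectator and the ethylene atmosphere holding back alkyne oligomerisation.

Step 3
Reactants: 5 N-methoxy-N-methyl-6-methylideneoct-7-enamide; 6 1-bromopentadecane
Product: 9 3-methylidenetricos-1-en-8-one, via pentadecylmagnesium bromide 7 (not isolated), via magnesium hemiaminal chelate 8 (not isolated)
Conditions: 6 (1.4 equiv), Mg turnings, I2 (cat.), THF, reflux; then add to 5, THF, 0 °C, 1 h; 1 M HCl, 0 °C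
Reagents that add atoms: none
Why: Weinreb ketone synthesis, in which the Grignard reagent adds once to give the five-membered magnesium chelate 8 that survives at 0 °C and collapses to the ketone only on acidic quench, so no tertiary alcohol should form and the diene, which has neither an acidic C–H nor an electrophilic site, is not touched.

Step 4
Reactants: 9 3-methylidenetricos-1-en-8-one; 10 vinylene carbonate
Product: 11 cis-5-(5-oxoicosyl)-3a,4,7,7a-tetrahydro-1,3-benzodioxol-2-one, racemic (3aR*,7aS*)
Conditions: 10 (8 equiv, neat), BHT (2 mol%), Ar, sealed tube, 170 °C, 24 h
Reagents that add atoms: none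
Why: Thermal Diels–Alder reaction in which the 2-alkylbuta-1,3-diene of 9 (its HOMO raised by the alkyl group, its s-cis form readily populated) and the electron-poor enediol carbonate 10 combine in a concerted suprafacial–suprafacial [4+2] cycloaddition, the closest known reaction type being the sealed-tube cycloaddition of vinylene carbonate with isoprene or 2,3-dimethylbutadiene. The single new ring, the six-membered carbocycle, is closed by intermolecular [4+2] annulation in which the σ-bonds C2'–C3' and C4'–C5' form in the same step, leaving the C1'=C6' double bond and a cis-fused cyclic carbonate. Both new stereocentres (C3a and C7a) should be cis because the dienophile is a Z-alkene locked in a five-membered ring and is attacked on one face; with no chiral element present the adduct is racemic, which does not matter since both centres become sp2 carbons in step 6. Regiochemistry and endo/exo selectivity do not arise, the dienophile being C2v-symmetric and the diene termini unsubstituted. The selectivity the step needs is chemoselectivity for cross-cycloaddition over diene dimerisation and radical polymerisation, which the large excess of neat 10, the radical inhibitor and the inert atmosphere are meant to secure, while the isolated dialkyl ketone is a thermal spectator.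

Step 5
Reactants: 11 cis-5-(5-oxoicosyl)-3a,4,7,7a-tetrahydro-1,3-benzodioxol-2-one
Product: 12 cis-4-(5-oxoicosyl)cyclohex-4-ene-1,2-diol, racemic (1R*,2S*)
Conditions: K2CO3 (0.2 equiv), MeOH, 0 °C to rt
Reagents that add atoms: none
Why: Base-catalysed transesterification (carbonate methanolysis), in which methoxide attacks the cyclic carbonate carbonyl twice and releases dimethyl carbonate, so neither C–O stereocentre, the ring alkene nor the chain ketone is affected.

Step 6
Reactants: 12 cis-4-(5-oxoicosyl)cyclohex-4-ene-1,2-diol
Product: 14 1-(3,4-dihydroxyphenyl)icosan-5-one, via cyclohex-4-ene-1,2-dione tautomer 13 (not isolated)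
Conditions: DMSO (6 equiv), (CF3CO)2O (4.5 equiv), CH2Cl2, −60 °C; add 12; Et3N (10 equiv), −60 °C to rt; dilute HCl work-up under Ar
Reagents that add atoms: none
Why: Swern-type oxidation with DMSO activated by trifluoroacetic anhydride (chosen because it should not tie a cis-diol up as a cyclic ester) converts both carbinols through their alkoxysulfonium ylides into 1,2-dione 13, which is the diketo tautomer of a catechol and should aromatise by two base-mediated enolisations, one away from each carbonyl, so the transient stereocentres vanish, no phenol protection is needed and the chain ketone, having no carbinol C–H, is left alone.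

**Compound list**

1 | hept-6-ynoic acid | C#CCCCCC(O)=O | starting material
2 | 1-(1H-imidazol-1-yl)hept-6-yn-1-one (acyl imidazole, formed in the flask, not isolated) | C#CCCCCC(=O)n1ccnc1 | intermediate
3 | N-methoxy-N-methylhept-6-ynamide | C#CCCCCC(=O)N(C)OC | intermediate
4 | ethylene | C=C | starting material
5 | N-methoxy-N-methyl-6-methylideneoct-7-enamide | C=CC(=C)CCCCC(=O)N(C)OC | intermediate
6 | 1-bromopentadecane | CCCCCCCCCCCCCCCBr | starting material
7 | pentadecylmagnesium bromide, C15H31MgBr (formed in the flask, not isolated) | CCCCCCCCCCCCCCC[Mg]Br | intermediate
8 | bromomagnesium 8-[methoxy(methyl)amino]-3-methylidenetricos-1-en-8-olate (magnesium hemiaminal chelate, formed in the flask, not isolated) | CCCCCCCCCCCCCCCC(O[Mg]Br)(N(C)OC)CCCCC(=C)C=C | intermediate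
9 | 3-methylidenetricos-1-en-8-one | C=CC(=C)CCCCC(=O)CCCCCCCCCCCCCCC | intermediate
10 | vinylene carbonate (1,3-dioxol-2-one) | O=C1OC=CO1 | starting material
11 | cis-5-(5-oxoicosyl)-3a,4,7,7a-tetrahydro-1,3-benzodioxol-2-one, racemic (3aR*,7aS*), one enantiomer drawn | CCCCCCCCCCCCCCCC(=O)CCCCC1=CC[C@H]2OC(=O)O[C@H]2C1 | intermediate
12 | cis-4-(5-oxoicosyl)cyclohex-4-ene-1,2-diol, racemic (1R*,2S*), one enantiomer drawn | CCCCCCCCCCCCCCCC(=O)CCCCC1=CC[C@@H](O)[C@@H](O)C1 | intermediate
13 | 4-(5-oxoicosyl)cyclohex-4-ene-1,2-dione (formed in the flask, not isolated) | CCCCCCCCCCCCCCCC(=O)CCCCC1=CCC(=O)C(=O)C1 | intermediate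
14 | 1-(3,4-dihydroxyphenyl)icosan-5-one | CCCCCCCCCCCCCCCC(=O)CCCCc1ccc(O)c(O)c1 | target

**Step count**

Total steps: 6. Longest linear sequence: 6 steps (1 → 3 → 5 → 9 → 11 → 12 → 14).

**Steps most likely to fail**

Step 4. The cross-cycloaddition with the sluggish dienophile may lose out to thermal dimerisation and polymerisation of the diene, or to polymerisation of the dienophile itself, at the temperature required. The fallback gives up building the ring and attaches the chain to a preformed, protected catechol. It leaves the route at 1-bromopentadecane 6, which is kept as its Grignard reagent 7, and rejoins at the target 14. Pent-4-ynoic acid would be converted as in step 1 (CDI, then MeNHOMe·HCl, CH2Cl2) into N-methoxy-N-methylpent-4-ynamide F1. Sonogashira coupling of this amide with 4-bromo-1,2-bis(benzyloxy)benzene (PdCl2(PPh3)2, CuI, Et3N, DMF, 80 °C) should give 5-[3,4-bis(benzyloxy)phenyl]-N-methoxy-N-methylpent-4-ynamide F2. Addition of 7 (THF, 0 °C, acidic quench) should give 1-[3,4-bis(benzyloxy)phenyl]icos-1-yn-5-one F3. Hydrogenation (H2, 10% Pd/C, EtOAc–EtOH, rt) should then saturate the alkyne and cleave both benzyl ethers in one operation to give 14, the non-benzylic ketone being left intact.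

Step 6. The freshly formed electron-rich catechol may be attacked by surplus electrophilic sulfonium species (ring methylthiomethylation), or the oxidation may stall at the ketol stage and lose water to a phenol. The fallback sets out from diol 12 and returns at 14. It replaces the activated sulfoxide by a hypervalent iodine oxidant that is deliberately allowed to overshoot: 2-iodoxybenzoic acid (about 4 equiv, DMSO, rt) should take 12 through the dione and the catechol to the ortho-quinone 4-(5-oxoicosyl)cyclohexa-3,5-diene-1,2-dione F4. This is reduced at once in the same flask with aqueous Na2S2O4 to give 14, so that no electrophile remains when the catechol is finally released.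

Step 2. The ruthenium carbene may decompose before the alkyne is consumed, or the product diene may be drawn into secondary metathesis and oligomerise. The fallback sets out from alkyne 3 and returns at diene 5, building the diene by cross-coupling instead. Markovnikov hydroiodination of 3 (NaI, Me3SiCl, H2O, MeCN, rt) should give 6-iodo-N-methoxy-N-methylhept-6-enamide F5. Suzuki–Miyaura coupling of this alkenyl iodide with CH2=CHBF3K (PdCl2(dppf), Cs2CO3, THF–H2O, 70 °C) should then deliver 5.

**Further compounds**

F1 | step 4 | N-methoxy-N-methylpent-4-ynamide | C#CCCC(=O)N(C)OC
F2 | step 4 | 5-[3,4-bis(benzyloxy)phenyl]-N-methoxy-N-methylpent-4-ynamide | CON(C)C(=O)CCC#Cc1ccc(OCc2ccccc2)c(OCc2ccccc2)c1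
F3 | step 4 | 1-[3,4-bis(benzyloxy)phenyl]icos-1-yn-5-one | CCCCCCCCCCCCCCCC(=O)CCC#Cc1ccc(OCc2ccccc2)c(OCc2ccccc2)c1
F4 | step 6 | 4-(5-oxoicosyl)cyclohexa-3,5-diene-1,2-dione | CCCCCCCCCCCCCCCC(=O)CCCCC1=CC(=O)C(=O)C=C1
F5 | step 2 | 6-iodo-N-methoxy-N-methylhept-6-enamide | C=C(I)CCCCC(=O)N(C)OC
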